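At 90.0 min the south run read 6.0% target and the south-east run 3.1%. The two runs differ in one charge, reagent, yet both read the same tautomer peak, 14.8% at 8.00 min.

| setting | south-east | south | flask |
|---|---|---|---|
| substrate | 0.40 M | 0.40 M | 0.40 M |
| reagent | 0.10 M (fed, over 2.5 min) | 0.15 M (fed, over 2.5 min) | 0.200 M (fed, over 2.5 min) |
| remark | run made earlier; the fed solution adds 0.25 times the starting volume | run made earlier; the fed solution adds 0.25 times the starting volume | the fed solution adds 0.25 times the starting volume |
| time |  |  | 2.5 h |

| run | time / min | tautomer / % | target / % |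
|---|---|---|---|
| south-east | 2.50 | 9.4 | 0 |
| south-east | 4.00 | 12.0 | 1.3 |
| south-east | 8.00 | 14.8 | 0.5 |
| south-east | 15.0 | 14.0 | 1.8 |
| south-east | 25.0 | 13.3 | 2.5 |
| south-east | 50.0 | 8.3 | 3.0 |
| south-east | 90.0 | 6.1 | 3.1 |
| south | 2.50 | 7.5 | 0.8 |
| south | 4.00 | 10.5 | 0 |
| south | 8.00 | 14.8 | 1.6 |
| south | 15.0 | 13.5 | 0.7 |
| south | 25.0 | 10.4 | 3.3 |
| south | 50.0 | 5.5 | 5.9 |
| south | 90.0 | 5.0 | 6.0 |

(each reading ± 1 percentage point)

- charges are per starting volume, the dose included; the dosed solution carries all of it

* the best time, 2.5 h at the latest, for tautomer
* the amount of tautomer, in percent of the substrate charged, at that time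

I wanted to know why the target readings ended apart while the tautomer peak readings matched. At 25.0 min, target per molar of reagent charged read 0.250 M⁻¹ in the south-east run and 0.220 M⁻¹ in the south run. Those agree within the scatter, so I took target formation as first order in reagent. I read tautomer's supply from its rise over the feed, averaged across both runs: 0.0338 min⁻¹ as a fraction of the substrate charged. The pooled mean target rate up to 25.0 min per molar, divided by that early supply, gave 0.275 M⁻¹. I called this the reagent's draw, the share of tautomer's supply taken to target per molar of reagent charged. At the mean charge of the runs it came to 3.43%, hardly any of the supply, so the peak readings stayed level while target rose with the charge.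

For the flask, at 0.200 M, the share became 5.49%. Scaling the peak reading by the part of the supply left, I expected 14.5% near 8.00 min.

The forecast gave 14% (12% to 16.5%) at 0.13 h (0.08 h to 0.2 h), noting “Reagent mainly speeds the later loss”. My height stood above its figure.

The flask gave 14.4% at 0.160 h, inside the forecast's height range and later than its time.

    substrate + reagent → isomer of the product (k = 0.00120 M⁻¹ s⁻¹)
    reagent + tautomer → target (k = 0.00200 M⁻¹ s⁻¹)
    substrate ⇌ tautomer (K = 0.360, k = 8.70 × 10⁻⁴ s⁻¹)
    substrate + tautomer → side product (k = 0.00520 M⁻¹ s⁻¹)

My 14.5% for the flask lay 0.100 percentage points from that height. The neighbouring flask differs from the flask in its reagent charge, 0.50 M. There the share comes to 13.8%, and the same scaling gives 13.2% tautomer at the peak. That neighbour gave 12.6%, and it ended with 18.6% target.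

Readings and results stem from a simulated flask for an exercise; scatter was added.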